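**Plan**

- Retrosynthetic cuts, in order: the C8 ester and C9 acetate; the furanone O–C3 bond (back to a macrocyclic γ-hydroxy ynone); C2–C3 (ring closure); C11=C13; the lactone bonds O1–C6 and C11–C7 together; C5–C6; C10–C1; what remains is L-fucose (C7–C10 and C14).
- Forward order: dioxolane from L-fucose → (4Z,6E)-diene → trans-γ-lactone (key step) → 10-membered carbocycle (Nozaki–Hiyama–Kishi) → bridging 3(2H)-furanone (transannular) → C8 ester, then C9 acetate.
- Enabling feature: C6 is allylic to C4=C5, so C6=C7 can be the end of a C4=C5–C6=C7 diene. Attack at C7 gives a C4–C5–C6 allyl radical/cation; a carboxyl closes the five-membered lactone ring (O1, C6, C7, C11, C12) at C6 and C4=C5 is restored.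
- Stereochemistry: C8 and C9 are bought (L-fucose C3, C4); C10 comes from chelation-controlled alkynylation; C7 and C6 are both set in the key step (C8 → C7 by 1,2-induction, C7 → C6 by trans ring closure); 4Z comes from anti-carbomagnesiation of propargyl alcohol.

Key step: step 10

Remark on numbering: all intermediates carry the germacranolide numbering of the target (C1–C10 ring carbons, C11–C13 lactone carbons, C14 = methyl on C10, C15 = methyl on C4).

**Route**

Step 1
Reactants: 1 L-fucose
Product: 2 3,4-O-isopropylidene-L-fucopyranose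
Conditions: 2,2-dimethoxypropane, TsOH (cat.), DMF, rt
Reagents that add atoms: 2,2-dimethoxypropane COC(C)(C)OC
Why: Kinetic acetal formation should take the only cis-diol (O3/O4) of the pyranose and leave the anomeric OH and 2-OH free.

Step 2
Reactants: 2 3,4-O-isopropylidene-L-fucopyranose
Product: 4 5-deoxy-2,3-O-isopropylidene-L-lyxofuranose, via formate aldehyde 3 (not isolated)
Conditions: NaIO4, NaHCO3, H2O/MeOH, 0 °C to rt
Reagents that add atoms: none
Why: Malaprade glycol cleavage of the hemiacetal-OH/2-OH pair should excise fucose C1 as formate, and the freed 10-OH recloses on the new C7 aldehyde; C8 and C9 are not touched.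

Step 3
Reactants: 4 5-deoxy-2,3-O-isopropylidene-L-lyxofuranose
Product: 5 (E)-vinyl iodide alcohol
Conditions: CrCl2, CHI3, THF, 0 °C to rt
Reagents that add atoms: iodoform IC(I)I
Why: Takai olefination of the open aldehyde form should add C6 as an (E)-iodoalkene under non-basic conditions, so the α-alkoxy centre C8 is not epimerised.

Step 4
Reactants: 5 (E)-vinyl iodide alcohol
Product: 6 methyl ketone
Conditions: Dess–Martin periodinane, pyridine, CH2Cl2, 0 °C
Reagents that add atoms: none
Why: Dess–Martin oxidation of the single secondary alcohol (C10) should give the methyl ketone without epimerising C9.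

Step 5
Reactants: 6 methyl ketone; 7 ethynyl(trimethyl)silane
Product: 9 tertiary propargylic alcohol (10S), via alkynylmagnesium bromide 8 (not isolated)
Conditions: 7, EtMgBr, THF, 0 °C to rt; then 6, MgBr2·OEt2, CH2Cl2/Et2O, −78 °C
Reagents that add atoms: none
Why: Chelation-controlled Grignard addition (Mg bridges the C10 carbonyl and the dioxolane O9, attack anti to C8) should set C10 with the O9/O10 syn relationship of the target.

Step 6
Reactants: 9 tertiary propargylic alcohol
Product: 10 triethylsilyl ether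
Conditions: TESOTf, 2,6-lutidine, CH2Cl2, −78 to 0 °C
Reagents that add atoms: triethylsilyl trifluoromethanesulfonate CC[Si](CC)(CC)OS(=O)(=O)C(F)(F)F
Why: Silylation masks the tertiary 10-OH so that it cannot trap the allyl cation in the key step.

Step 7
Reactants: 11 prop-2-yn-1-ol
Product: 13 (2Z)-3-iodo-2-methylprop-2-en-1-ol, via alkenylmagnesium alkoxide 12 (not isolated)
Conditions: MeMgBr, CuI (10 mol%), THF, −10 °C to rt; then I2, −78 to 0 °C
Reagents that add atoms: methylmagnesium bromide C[Mg]Br; iodine II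
Why: Copper-catalysed, alkoxide-directed anti-carbomagnesiation followed by iodinolysis with retention should give the Z-alkene that becomes C4=C5 (C3 cis to the future C6).

Step 8
Reactants: 13 (2Z)-3-iodo-2-methylprop-2-en-1-ol
Product: 14 TBDPS ether
Conditions: TBDPSCl, imidazole, DMF, rt
Reagents that add atoms: tert-butyl(chloro)diphenylsilane CC(C)(C)[Si](Cl)(c1ccccc1)c1ccccc1
Why: Silylation gives an acid-stable O3 ether that survives the acetic acid medium of the key step.

Step 9
Reactants: 14 TBDPS ether; 10 triethylsilyl ether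
Product: 17 (4Z,6E)-diene, via alkenyllithium 15 (not isolated), via alkenylzinc chloride 16 (not isolated)
Conditions: 14, t-BuLi, Et2O, −78 °C; ZnCl2, THF, −78 to 0 °C; then 10, Pd(PPh3)4 (5 mol%), THF, rt
Reagents that add atoms: none
Why: Negishi coupling of the (Z)-alkenylzinc with the (E)-alkenyl iodide forms C5–C6 with retention of both geometries.

Step 10
Reactants: 17 (4Z,6E)-diene; 18 malonic acid
Product: 19 trans-γ-lactone acid (6R,7S; C11 epimers)
Conditions: Mn(OAc)3·2H2O (2.2 equiv, portionwise), KOAc, AcOH, 25–40 °C, N2, 0.02 M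
Reagents that add atoms: none
Why: Mn(III) oxidises malonic acid to the electrophilic radical •CH(CO2H)2, which adds to C7, the CH terminus of the C4=C5–C6=C7 diene, to give the C4–C5–C6 allyl radical; a second Mn(III) oxidises it to the allyl cation and one carboxyl closes at C6 with return of C4=C5 (closest known reaction type: Mn(OAc)3 carbolactonisation of alkenes and 1,3-dienes with malonic or cyanoacetic acid). The lactone ring (O1, C6, C7, C11, C12) closes by 5-exo attack of the carboxyl oxygen on the cationic C6, so the whole event is a radical-addition/polar-closure [3+2] annulation. C7 is controlled by the C8 dioxolane centre: in the inside-alkoxy arrangement the C8–O8 bond lies in the alkene plane and the radical attacks anti to the bulky C9 substituent, which gives the C11/O8 erythro relationship (the same sense as the empirical rule for osmylation of allylic ethers). C6 is controlled by C7 during closure, the C5 alkenyl and C8 groups taking trans positions on the forming ring. The step needs attack at C7 and not C4 (C4 is fully substituted, and attack at C7 gives the more substituted allyl radical), retention of 4Z (oxidation and closure should outrun rotation of the allyl intermediate) and a stop at the mono-lactone (excess malonic acid, low temperature); the O3 and O10 silyl ethers keep those oxygens from trapping the cation.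

Step 11
Reactants: 19 trans-γ-lactone acid
Product: 20 α-methylene-γ-lactone
Conditions: 37% aq. HCHO, N-methylaniline, NaOAc, AcOH, rt
Reagents that add atoms: formaldehyde C=O
Why: Decarboxylative Mannich methylenation should remove the helper carboxyl as CO2 and install C13, which also erases the C11 stereocentre.

Step 12
Reactants: 20 α-methylene-γ-lactone
Product: 21 diol alkyne (3-OH, 10-OH, C2–H)
Conditions: TBAF, AcOH (1:1), THF, 0 °C to rt
Reagents that add atoms: none
Why: Buffered fluoride desilylation should cleave the TBDPS and TES ethers and the alkynyl C–Si bond in one operation without adding to the methylene lactone.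

Step 13
Reactants: 21 diol alkyne
Product: 22 iodoalkyne
Conditions: NIS, AgNO3 (10 mol%), acetone, rt, dark
Reagents that add atoms: N-iodosuccinimide O=C1CCC(=O)N1I
Why: Silver-catalysed iodination of the terminal alkyne C–H is selective over the electron-poor and trisubstituted alkenes.

Step 14
Reactants: 22 iodoalkyne
Product: 23 (Z)-enal
Conditions: Dess–Martin periodinane, pyridine, CH2Cl2, 0 °C
Reagents that add atoms: none
Why: Dess–Martin oxidation of the primary allylic alcohol under buffered conditions should give the C3 aldehyde without Z/E isomerisation; the tertiary 10-OH is inert.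

Step 15
Reactants: 23 (Z)-enal
Product: 24 10-membered carbocyclic alcohol (C3 epimers)
Conditions: CrCl2 (8 equiv), NiCl2 (2 mol%), THF, rt, syringe-pump addition, 2 mM
Reagents that add atoms: none
Why: Intramolecular Nozaki–Hiyama–Kishi addition of the alkynylchromium species to the aldehyde forms C2–C3 chemoselectively in the presence of the lactone; the new C3 carbinol centre is removed in the next step.

Step 16
Reactants: 24 10-membered carbocyclic alcohol
Product: 25 macrocyclic γ-hydroxy ynone
Conditions: Dess–Martin periodinane, pyridine, CH2Cl2, 0 °C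
Reagents that add atoms: none
Why: Dess–Martin oxidation of the doubly activated C3 alcohol gives the ynone; the tertiary 10-OH cannot be oxidised.

Step 17
Reactants: 25 macrocyclic γ-hydroxy ynone
Product: 26 8,9-O-isopropylidene furanoheliangolide
Conditions: (4-CF3C6H4)3PAuCl (5 mol%), AgOTf (5 mol%), toluene, rt
Reagents that add atoms: none
Why: Gold(I)-catalysed cycloisomerisation of a γ-hydroxyalkynone to a 3(2H)-furanone should, transannularly, bond O10 to C3 and leave the carbonyl on C1, with C10 unchanged.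

Step 18
Reactants: 26 8,9-O-isopropylidene furanoheliangolide
Product: 27 8,9-diol
Conditions: TFA/H2O (9:1), CH2Cl2, 0 °C to rt
Reagents that add atoms: none
Why: Acidic acetal hydrolysis frees the 8,9-diol; lactone, furanone and alkenes are stable to aqueous acid.

Step 19
Reactants: 28 acetaldehyde; 29 tert-butyl acrylate
Product: 30 tert-butyl 3-hydroxy-2-methylidenebutanoate
Conditions: DABCO (cat.), neat, rt
Reagents that add atoms: none
Why: Morita–Baylis–Hillman reaction joins the acrylate α-carbon to the aldehyde; the carbinol centre is lost later.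

Step 20
Reactants: 30 tert-butyl 3-hydroxy-2-methylidenebutanoate
Product: 31 tert-butyl 3-acetoxy-2-methylidenebutanoate
Conditions: Ac2O, pyridine, DMAP (cat.), CH2Cl2, 0 °C to rt
Reagents that add atoms: acetic anhydride CC(=O)OC(C)=O
Why: Standard acetylation of the secondary allylic alcohol.

Step 21
Reactants: 31 tert-butyl 3-acetoxy-2-methylidenebutanoate
Product: 32 tert-butyl (2E)-2-(acetoxymethyl)but-2-enoate
Conditions: DABCO (cat.), THF, 60 °C
Reagents that add atoms: none
Why: Amine-catalysed SN2′/SN2′ allylic transposition of the acetate should give the thermodynamic trisubstituted alkene with the methyl trans to the ester (E).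

Step 22
Reactants: 32 tert-butyl (2E)-2-(acetoxymethyl)but-2-enoate
Product: 33 (2E)-2-(acetoxymethyl)but-2-enoic acid
Conditions: TFA, CH2Cl2, 0 °C to rt
Reagents that add atoms: none
Why: Acidolysis of the tert-butyl ester leaves the primary allylic acetate and the alkene geometry intact.

Step 23
Reactants: 27 8,9-diol; 33 (2E)-2-(acetoxymethyl)but-2-enoic acid
Product: 34 8-O-acyl 9-alcohol
Conditions: EDC·HCl, DMAP (0.2 equiv), CH2Cl2, −10 to 0 °C
Reagents that add atoms: none
Why: Steglich esterification should take the less hindered 8-OH, because the 9-OH is neopentylic (next to quaternary C10).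

Step 24
Reactants: 34 8-O-acyl 9-alcohol
Product: 35 target compound
Conditions: Ac2O, pyridine, DMAP (cat.), CH2Cl2, rt
Reagents that add atoms: acetic anhydride CC(=O)OC(C)=O
Why: Acetylation of the remaining hindered 9-OH under mild conditions completes the target.

**Compound list**

1 | L-fucose (6-deoxy-L-galactopyranose, anomers) | C[C@@H]1OC(O)[C@@H](O)[C@H](O)[C@@H]1O | starting material
2 | 3,4-O-isopropylidene-L-fucopyranose | C[C@@H]1OC(O)[C@@H](O)[C@@H]2OC(C)(C)O[C@H]12 | intermediate
3 | 5-deoxy-4-O-formyl-2,3-O-isopropylidene-aldehydo-L-lyxose (formate aldehyde) | O=C[C@@H]1OC(C)(C)O[C@@H]1[C@H](C)OC=O | intermediate (not isolated)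
4 | 5-deoxy-2,3-O-isopropylidene-L-lyxofuranose (anomers) | C[C@@H]1OC(O)[C@@H]2OC(C)(C)O[C@H]12 | intermediate
5 | (1S)-1-[(4R,5S)-5-[(E)-2-iodoethenyl]-2,2-dimethyl-1,3-dioxolan-4-yl]ethan-1-ol | I/C=C/[C@@H]1OC(C)(C)O[C@@H]1[C@H](C)O | intermediate
6 | 1-[(4S,5S)-5-[(E)-2-iodoethenyl]-2,2-dimethyl-1,3-dioxolan-4-yl]ethan-1-one | I/C=C/[C@@H]1OC(C)(C)O[C@@H]1C(C)=O | intermediate
7 | ethynyl(trimethyl)silane | C#C[Si](C)(C)C | starting material
8 | [(trimethylsilyl)ethynyl]magnesium bromide | C[Si](C)(C)C#C[Mg]Br | intermediate (not isolated)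
9 | (2S)-2-[(4S,5S)-5-[(E)-2-iodoethenyl]-2,2-dimethyl-1,3-dioxolan-4-yl]-4-(trimethylsilyl)but-3-yn-2-ol | I/C=C/[C@@H]1OC(C)(C)O[C@@H]1[C@@](C)(O)C#C[Si](C)(C)C | intermediate
10 | triethylsilyl ether of 9 (8S,9S,10S) | I/C=C/[C@@H]1OC(C)(C)O[C@@H]1[C@@](C)(O[Si](CC)(CC)CC)C#C[Si](C)(C)C | intermediate
11 | prop-2-yn-1-ol | C#CCO | starting material
12 | bromomagnesium (2Z)-3-(bromomagnesio)-2-methylprop-2-en-1-olate | C/C(CO[Mg]Br)=C/[Mg]Br | intermediate (not isolated)
13 | (2Z)-3-iodo-2-methylprop-2-en-1-ol | C/C(CO)=C/I | intermediate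
14 | tert-butyl{[(2Z)-3-iodo-2-methylprop-2-en-1-yl]oxy}diphenylsilane | C/C(CO[Si](c1ccccc1)(c1ccccc1)C(C)(C)C)=C/I | intermediate
15 | (1Z)-3-(tert-butyldiphenylsilyloxy)-2-methylprop-1-enyllithium | C/C(CO[Si](c1ccccc1)(c1ccccc1)C(C)(C)C)=C/[Li] | intermediate (not isolated)
16 | (1Z)-3-(tert-butyldiphenylsilyloxy)-2-methylprop-1-enylzinc chloride | C/C(CO[Si](c1ccccc1)(c1ccccc1)C(C)(C)C)=C/[Zn]Cl | intermediate (not isolated)
17 | (4Z,6E)-diene: TBDPSO–C3H2–C4(CH3)=C5H–C6H=C7H–[C8,C9 acetonide]–C10(CH3)(OTES)–C1≡C2–SiMe3, (8S,9S,10S) | C/C(CO[Si](c1ccccc1)(c1ccccc1)C(C)(C)C)=C/C=C/[C@@H]2OC(C)(C)O[C@@H]2[C@@](C)(O[Si](CC)(CC)CC)C#C[Si](C)(C)C | intermediate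
18 | malonic acid | OC(=O)CC(=O)O | starting material
19 | trans-γ-lactone acid: 2-oxooxolane-3-carboxylic acid with the (Z)-alkenyl group on C6 and the dioxolanyl group on C7, (6R,7S,8S,9S,10S), C11 epimers | C/C(CO[Si](c1ccccc1)(c1ccccc1)C(C)(C)C)=C/[C@H]2OC(=O)C(C(=O)O)[C@@H]2[C@@H]3OC(C)(C)O[C@@H]3[C@@](C)(O[Si](CC)(CC)CC)C#C[Si](C)(C)C | intermediate
20 | α-methylene-γ-lactone (6R,7S,8S,9S,10S), silyl groups as in 19 | C/C(CO[Si](c1ccccc1)(c1ccccc1)C(C)(C)C)=C/[C@H]2OC(=O)C(=C)[C@@H]2[C@@H]3OC(C)(C)O[C@@H]3[C@@](C)(O[Si](CC)(CC)CC)C#C[Si](C)(C)C | intermediate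
21 | desilylated lactone: 3-OH, 10-OH, terminal C1≡C2–H (6R,7S,8S,9S,10S) | C/C(CO)=C/[C@H]1OC(=O)C(=C)[C@@H]1[C@@H]2OC(C)(C)O[C@@H]2[C@@](C)(O)C#C | intermediate
22 | iodoalkyne (C2–I) of 21 | C/C(CO)=C/[C@H]1OC(=O)C(=C)[C@@H]1[C@@H]2OC(C)(C)O[C@@H]2[C@@](C)(O)C#CI | intermediate
23 | (Z)-enal (C3 aldehyde) iodoalkyne | C/C(C=O)=C/[C@H]1OC(=O)C(=C)[C@@H]1[C@@H]2OC(C)(C)O[C@@H]2[C@@](C)(O)C#CI | intermediate
24 | 10-membered carbocycle: 3-hydroxy-1-yne-4(Z)-ene, 10-OH, 6,12-olide, 8,9-acetonide (C3 epimers) | C/C1=C/[C@H]2OC(=O)C(=C)[C@@H]2[C@@H]3OC(C)(C)O[C@@H]3[C@@](C)(O)C#CC1O | intermediate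
25 | macrocyclic γ-hydroxy ynone (3-oxo-1-yne, 10-OH) | C/C1=C/[C@H]2OC(=O)C(=C)[C@@H]2[C@@H]3OC(C)(C)O[C@@H]3[C@@](C)(O)C#CC1=O | intermediate
26 | 8,9-O-isopropylidene furanoheliangolide (6R,7S,8S,9S,10R) | C=C1C(=O)O[C@@H]2/C=C(/C)C3=CC(=O)[C@](C)(O3)[C@H]4OC(C)(C)O[C@H]4[C@@H]12 | intermediate
27 | 8,9-dihydroxy furanoheliangolide (6R,7R,8S,9S,10R) | C=C1C(=O)O[C@@H]2/C=C(/C)C3=CC(=O)[C@](C)(O3)[C@@H](O)[C@@H](O)[C@@H]12 | intermediate
28 | acetaldehyde | CC=O | starting material
29 | tert-butyl acrylate | C=CC(=O)OC(C)(C)C | starting material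
30 | tert-butyl 3-hydroxy-2-methylidenebutanoate (racemic) | CC(O)C(=C)C(=O)OC(C)(C)C | intermediate
31 | tert-butyl 3-acetoxy-2-methylidenebutanoate (racemic) | CC(OC(C)=O)C(=C)C(=O)OC(C)(C)C | intermediate
32 | tert-butyl (2E)-2-(acetoxymethyl)but-2-enoate | CC(C)(C)OC(=O)/C(=C/C)COC(C)=O | intermediate
33 | (2E)-2-(acetoxymethyl)but-2-enoic acid | OC(=O)/C(=C/C)COC(C)=O | intermediate
34 | 8-O-[(2E)-2-(acetoxymethyl)but-2-enoyl] 9-hydroxy furanoheliangolide | C=C1C(=O)O[C@@H]2/C=C(/C)C3=CC(=O)[C@](C)(O3)[C@@H](O)[C@@H](OC(=O)/C(=C/C)COC(C)=O)[C@@H]12 | intermediate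
35 | CNP0325609.1 (6R,7S,8S,9S,10R; 4Z) | C=C1C(=O)O[C@@H]2/C=C(/C)C3=CC(=O)[C@](C)(O3)[C@@H](OC(C)=O)[C@@H](OC(=O)/C(=C/C)COC(C)=O)[C@@H]12 | target

**Count and risks**

Total steps: 24. Longest linear sequence: 18 steps (1–6, 9–18, 23, 24).

The three steps most likely to fail:

Step 10 (carbolactonisation). The radical may add with poor facial selectivity at C7, since 1,2-induction from C8 across an E-alkene is only moderate. The product may be oxidised further to a spiro-dilactone, acetate may capture the allyl cation, and the 4Z geometry may be lost. The fallback sets out from 17 and returns at 19. Rhodium(II)-catalysed cyclopropanation of the C6=C7 bond with bis(2,2,2-trichloroethyl) diazomalonate would give the bis(trichloroethyl) vinylcyclopropane-1,1-dicarboxylate F1. Zinc in acetic acid would remove both esters to give the vinylcyclopropane-1,1-dicarboxylic acid F2. On gentle warming in acetic acid its donor–acceptor ring should open at the allylic C6–C11 bond and reclose through a carboxyl oxygen at C6, the known lactonisation of 2-vinylcyclopropane-1,1-dicarboxylic acids, to give 19.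

Step 15 (ring closure). Oligomerisation may outrun closure of the strained 10-membered enyne ring, and the alkynylchromium species may be reduced or protonated before it reaches the aldehyde. The fallback sets out from 21 and returns at 25. Dess–Martin oxidation would give the terminal-alkyne (Z)-enal F3 and Pinnick oxidation the (Z)-enoic acid F4. Conversion to the acid chloride with 1-chloro-N,N,2-trimethylpropenylamine, then an intramolecular palladium/copper-catalysed acyl Sonogashira coupling with the C2–H alkyne at high dilution, would form C2–C3 and deliver ynone 25 directly. This bypasses 22, 23 and 24.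

Step 23 (selective esterification). The acyl group may go to both hydroxyls, or migrate between the cis-vicinal O8 and O9. The fallback sets out from 27 and returns at 35. Trimethyl orthoacetate with PPTS would give the cyclic 8,9-orthoacetate F5. Mild aqueous acetic acid should open it with the acetate left on the more hindered O9, giving the 9-acetate 8-alcohol F6. Esterification of the free 8-OH with 33 (EDC·HCl, DMAP) would then give 35, so the two acyl groups are installed in the reverse order.

**Further compounds**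

F1 | step 10 | bis(2,2,2-trichloroethyl) cyclopropane-1,1-dicarboxylate over C6, C7 and C11 of diene 17 | C/C(CO[Si](c1ccccc1)(c1ccccc1)C(C)(C)C)=C/[C@@H]2[C@H](C2(C(=O)OCC(Cl)(Cl)Cl)C(=O)OCC(Cl)(Cl)Cl)[C@@H]3OC(C)(C)O[C@@H]3[C@@](C)(O[Si](CC)(CC)CC)C#C[Si](C)(C)C
F2 | step 10 | the corresponding vinylcyclopropane-1,1-dicarboxylic acid | C/C(CO[Si](c1ccccc1)(c1ccccc1)C(C)(C)C)=C/[C@@H]2[C@H](C2(C(=O)O)C(=O)O)[C@@H]3OC(C)(C)O[C@@H]3[C@@](C)(O[Si](CC)(CC)CC)C#C[Si](C)(C)C
F3 | step 15 | terminal-alkyne (Z)-enal (C3 aldehyde, C2–H) | C/C(C=O)=C/[C@H]1OC(=O)C(=C)[C@@H]1[C@@H]2OC(C)(C)O[C@@H]2[C@@](C)(O)C#C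
F4 | step 15 | terminal-alkyne (Z)-enoic acid (C3 acid, C2–H) | C/C(C(=O)O)=C/[C@H]1OC(=O)C(=C)[C@@H]1[C@@H]2OC(C)(C)O[C@@H]2[C@@](C)(O)C#C
F5 | step 23 | cyclic 8,9-(1-methoxyethylidene) orthoacetate of 27 | C=C1C(=O)O[C@@H]2/C=C(/C)C3=CC(=O)[C@](C)(O3)[C@H]4OC(C)(OC)O[C@H]4[C@@H]12
F6 | step 23 | 9-O-acetyl 8-hydroxy furanoheliangolide | C=C1C(=O)O[C@@H]2/C=C(/C)C3=CC(=O)[C@](C)(O3)[C@@H](OC(C)=O)[C@@H](O)[C@@H]12
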